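## Structural features

The target is a 2,3-dihydrobenzofuran in which ring A (C3a–C7a) is fused to the O1–C2–C3 ring and carries a hydroxyl group at C6 and an (E)-4-hydroxystyryl group at C4. C2 bears a 3,4-dihydroxyphenyl (catechol) ring and C3 a 3,5-dihydroxyphenyl (resorcinol) ring; the two carbons are adjacent stereocentres, both S, with the aryl groups trans. C3 is the congested position, since it lies between the C2 aryl group and the styryl group on C4. Three elements are fragile: the C2–O1 bond, a benzylic aryl ether that ionises under protic or Lewis acid because the C2 aryl ring is para-oxygenated; the electron-rich stilbene, which strong acid protonates so that the neighbouring resorcinol ring can add to it; and the six phenols, the catechol above all, which oxidise in base under air. The real difficulty is therefore to set the trans-(2S,3S) pair beside a fully substituted ring position and to reach six free phenols without strong acid. The key step exploits the resorcinol ring on C3: its ipso carbon, one ortho CH, the two C–OH carbons with the CH between them, and the other ortho CH are the carbons C1'–C6' of a 3,5-dioxohexanoyl chain bound to C3 through C1' (primed numbers denote this chain throughout). One aldol bond, C1'–C6', therefore grows the whole ring from a carboxyl carbon on C3, which a stereospecific ring contraction of a flavanone can place there trans to the C2 aryl group.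

## Logic of the disconnections

**18 from 17.** The four O–CH2Ph bonds (at C6 of ring A, on the styryl ring and on the catechol ring) are cut last. Benzyl is used on these spectator phenols in place of methyl, because removing methyl ethers would need BBr3, which ionises C2–O1 and protonates the stilbene. The gain is that every earlier intermediate is a robust ether that tolerates carbanions, hydroxide, acid and palladium. The demand is complete cleavage of four ethers at −78 °C with BCl3 and a cation scavenger, without benzylation of the electron-rich rings.

**17 from 15 (key disconnection).** The bond between the ipso carbon and one ortho carbon of the resorcinol ring (C1'–C6') is cut and the two C–OH carbons are read as ketones. A 5-substituted resorcinol is the aldol fold of a 1,3,5-triketone, so the whole aryl ring collapses to an acyl group on C3, and the most hindered aryl–C(sp3) bond of the target never has to be made by coupling. The gain is one ring and a return to a C3 carbonyl compound whose trans configuration is the thermodynamic one. The demand is that the aldol of the methyl terminus onto the hindered C1' ketone outrun loss of O1 from the C3 enolate, and that C3 be trans before it is locked.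

**15 from 11 and 12.** The C1'–C2' bond is cut: a Claisen-type acylation of the terminal carbanion of 14, the dianion of 12. This uses the simplest five-carbon partner and leaves only a carboxyl group on the heterocycle. The demand is severe, because C3–H of the acyl donor is benzylic and α to the carbonyl, so a methyl ester would be deprotonated by 14 instead of attacked. The carboxyl group of 11 is therefore activated as its imidazolide in 13, which accepts the carbanion at −78 °C.

**11 from 9, and 9 from 7 and 8.** The O–CH3 bond of the ester is cut first, then the C4–Cα bond between ring A and the styryl group. The stilbene is disconnected here because an electron-rich alkene would not survive the oxidative rearrangement that makes 7, while an aryl triflate would not survive the carbanion and hydroxide chemistry after 9. The gain is a commercial styrene and a heterocycle whose C4 is held as a triflate. The demand is a linear, E-selective Heck coupling at a triflate ortho to the C3 substituent under a base too weak to enolise the ester, and an ester cleavage that does not open the ring.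

**7 from 5.** The C3–C3a bond is cut and C3a is re-attached to the ester carbon, which turns the dihydrofuran back into a chromanone. The C3 stereocentre disappears: in the forward direction it is created trans to the C2 aryl group by a stereospecific 1,2-shift, so only one stereocentre needs a catalyst. The demand is that ring A migrate (not ring B or hydride) and that C2 keep its configuration in the acidic medium.

**5 from 3 and 4.** The C2–aryl bond is cut; forward, the aryl group of 4 adds to C2 of the enone of 3 under a chiral palladium catalyst. This is the only reagent-controlled stereocentre of the route. The gain is a flat, achiral heterocycle and a catalogue boronic acid. The demand is high facial selectivity and a catalyst that leaves the aryl triflate alone.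

**3 from 2, and 2 from 1.** The O–SO2CF3 bond at C5 and the O–CH2Ph bond at C7 are cut. The C5 hydroxyl of 1 is hydrogen-bonded to the carbonyl, so O7 is benzylated first and O5 then becomes the leaving group that ends as C4 of the benzofuran. The gain is a catalogue chromone; the demand is mono-alkylation at O7.

## Other disconnections considered

**Alternative 1:** The cut is C3–C3a with re-attachment of C3a to the carboxyl carbon, taking ester A1 back to flavanone A2. Forward, PhI(OAc)2 and H2SO4 in HC(OMe)3 convert A2 through its enol ether into a C3 iodane; ring A shifts from the former carbonyl carbon to C3 anti to the departing iodobenzene, and that carbon ends as the methyl ester of A1.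
- In its favour: the shift is stereospecific, C2 is untouched, the trans relation follows from the diequatorial intermediate, and the triflate remains as a handle. On the construction of the heterocycle it is the equal of the chosen plan, which uses the same reaction in step 4 on a benzyl-protected analogue.
- Against it as the strategic centre: it ends at an ester, so the whole 3,5-dioxygenated ring must still be placed on the most hindered carbon. One way on is the triketone fold of the chosen plan. The other is a decarboxylative arylation after ester hydrolysis, which would be one step shorter (a point in its favour) but requires coupling a benzylic radical flanked by two ortho substituents and carrying a β-aryloxy group.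
- The methyl ethers of A1 also commit the end game to a Lewis-acid demethylation of a skeleton that ionises at C2–O1.
- Comparison: the two plans share the rearrangement. They differ in whether the resorcinol ring arrives as a preformed aryl nucleophile or is grown from the carboxyl carbon; the chosen plan avoids a C(sp3)–aryl coupling at the price of base-sensitive β-aryloxy carbonyl intermediates.

**Alternative 2:** The cut is C2–C3. Hydrazone A4 is oxidised with MnO2 and the diazo function is decomposed by Rh2(PTAD)4, the enantiomer that delivers 3S being chosen; the donor/donor carbene at the future C3 inserts into a benzylic C–H bond of the 3,4-dimethoxybenzyl ether and closes the ring as the cis isomer A3.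
- In its favour: both aryl groups are already in place, the S configuration at C3 comes directly from the catalyst, and no carbonyl group is ever on C3, so enolisation and β-elimination do not arise. It also needs fewer steps to the ring system; on convergence and step economy it is the better plan.
- Against it here: A3 has C2 in the wrong configuration, so an acid-mediated epimerisation through reversible opening of C2–O1 is needed to reach A5. This is best done on the bromide before the stilbene exists, and is plausible because C3 cannot epimerise.
- The hydrazone must be formed on a ketone carbon flanked by two ortho substituents, and insertion selectivity for a di-ortho-substituted diaryl carbene is less secure than in simpler cases.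
- A5 still needs the Heck coupling and removal of five methyl ethers, the acid end game that the chosen plan avoids; benzyl ethers would add competing benzylic C–H bonds.
- Comparison: the chosen plan sets C2 by catalyst and C3 by a stereospecific shift with no correction step; the alternative sets C3 by catalyst and corrects C2 afterwards. Stereocontrol is of comparable quality.

**Alternative 3:** The cuts are O1–C7a and C3–C3a. CsF releases an aryne from silyl triflate A8; the oxygen of enantiopure trans-epoxide A7 adds to the aryne carbon remote from bromine, the benzylic C–O bond on the 3,5-dimethoxyphenyl side opens, and the aryl anion next to bromine captures that carbon to give A6.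
- In its favour: the highest convergence of the four plans, both stereocentres drawn from an epoxide, the resorcinol ring present from the start, and no base-sensitive carbonyl on C3. On these points it is the equal or the better of the chosen plan.
- Against it here: C3–O must break in preference to C2–O, which rests only on the electronic difference between a 3,5-dimethoxyphenyl group (both methoxy groups meta, so not strongly cation-stabilising) and the bis-mesylated ring.
- Capture at C3 must occur with retention (the anion is tethered on the face of the leaving oxygen); A7 is drawn as the 2R,3R isomer on that assumption. Any free benzylic cation would erode both the trans relation and the enantiomeric purity.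
- The aryl anion sits ortho to bromine and can expel bromide instead of closing the ring.
- Two mesylates and three methyl ethers must then be removed by different methods, again including a Lewis-acid demethylation.
- Comparison: step count is roughly equal, since A7 and A8 each take several steps in parallel. Mechanistically it stakes both stereocentres on one ionising step, whereas the chosen plan separates them into a catalyst-controlled addition and a stereospecific shift.

Key step: step 8

Assumption: 5,7-dihydroxychromone, 3,4-bis(benzyloxy)phenylboronic acid and 4-(benzyloxy)styrene are taken as catalogue compounds.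

## Route

**Step 1**
Reactants: 1 5,7-dihydroxy-4H-chromen-4-one
Product: 2 7-(benzyloxy)-5-hydroxy-4H-chromen-4-one
Conditions: BnBr (1.05 equiv), K2CO3, acetone, reflux
Reagents that add atoms: benzyl bromide, BrCc1ccccc1
Why: Williamson etherification; the C5 hydroxyl is held in a hydrogen bond to the C4 carbonyl and is much less acidic and nucleophilic than the C7 hydroxyl, so one equivalent of benzyl bromide should alkylate O7 selectively.

**Step 2**
Reactants: 2 7-(benzyloxy)-5-hydroxy-4H-chromen-4-one
Product: 3 7-(benzyloxy)-4-oxo-4H-chromen-5-yl trifluoromethanesulfonate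
Conditions: Tf2O, pyridine, CH2Cl2, 0 °C → rt
Reagents that add atoms: trifluoromethanesulfonic anhydride, O=S(=O)(OS(=O)(=O)C(F)(F)F)C(F)(F)F
Why: O-sulfonylation of the chelated phenol, the usual way to turn 5-hydroxychromones into coupling partners; the benzyl ether and the pyranone are inert at 0 °C, and the triflate is installed before C2 becomes a stereocentre so that no base meets the flavanone later.

**Step 3**
Reactants: 3 7-(benzyloxy)-4-oxo-4H-chromen-5-yl trifluoromethanesulfonate; 4 3,4-bis(benzyloxy)phenylboronic acid
Product: 5 (2S)-7-(benzyloxy)-2-[3,4-bis(benzyloxy)phenyl]-4-oxochroman-5-yl trifluoromethanesulfonate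
Conditions: Pd(OCOCF3)2 (5 mol%), (R)-t-BuPyOx (6 mol%), NH4PF6 (30 mol%), H2O (5 equiv), ClCH2CH2Cl, 60 °C
Reagents that add atoms: none
Why: Asymmetric conjugate addition of an arylboronic acid to a chromone by cationic divalent palladium with a pyridine-oxazoline ligand: transmetalation, insertion of the enone and protonation of the palladium enolate by water keep the metal divalent, so the aryl triflate is not engaged. C2 is set by the ligand, whose tert-butyl group blocks one face of the coordinated enone at insertion; the R ligand is chosen because the S ligand gives the 2R series with cyclic enones and chromones, and the sense is to be confirmed by circular dichroism before going on.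

**Step 4**
Reactants: 5 (2S)-flavanone triflate
Product: 7 methyl (2S,3S)-6-(benzyloxy)-2-[3,4-bis(benzyloxy)phenyl]-4-(trifluoromethylsulfonyloxy)-2,3-dihydrobenzofuran-3-carboxylate, via methyl enol ether 6 (not isolated)
Conditions: PhI(OAc)2 (1.2 equiv), H2SO4 (1 equiv), HC(OMe)3, 0 °C → rt; then H2O, NaHCO3
Reagents that add atoms: trimethyl orthoformate, COC(OC)OC (methoxy group); water, O (acyl oxygen, by hydrolysis of the orthoester on work-up)
Why: Oxidative ring contraction of a flavanone by a trivalent iodine reagent (semipinacol-type 1,2-aryl shift): enol ether 6 is attacked at C3 by the iodane trans to the C2 aryl group, and ring A, whose migrating carbon is activated by O1 (ortho) and the C7 benzyloxy group (para), shifts from C4 to C3 anti to the departing iodobenzene while C4 becomes the ester carbon. C2 is untouched and C3 forms with inversion at the carbon–iodine bond, which from the diequatorial intermediate gives the trans (2S,3S) ester; any cis isomer can equilibrate to trans at the enolisable C3. Benzyl ethers and the triflate are stable to H2SO4 in HC(OMe)3, and no alkene is present yet.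

**Step 5**
Reactants: 7 trans ester triflate; 8 4-(benzyloxy)styrene
Product: 9 methyl (2S,3S)-6-(benzyloxy)-2-[3,4-bis(benzyloxy)phenyl]-4-[(E)-4-(benzyloxy)styryl]-2,3-dihydrobenzofuran-3-carboxylate
Conditions: PdCl2(PPh3)2 (5 mol%), LiCl, Et3N, DMF, 90 °C
Reagents that add atoms: none
Why: Heck reaction of an aryl triflate: after oxidative addition of zerovalent palladium, LiCl converts the aryl–palladium triflate into the neutral chloride, which favours insertion at the terminal alkene carbon and, after syn β-hydride elimination, the linear E-stilbene. Et3N is too weak to enolise the C3 ester, so the ring and both stereocentres stay intact.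

**Step 6**
Reactants: 9 methyl ester
Product: 11 (2S,3S)-6-(benzyloxy)-2-[3,4-bis(benzyloxy)phenyl]-4-[(E)-4-(benzyloxy)styryl]-2,3-dihydrobenzofuran-3-carboxylic acid, via trimethylstannyl ester 10 (not isolated)
Conditions: Me3SnOH (5 equiv), ClCH2CH2Cl, 80 °C; then 0.5 M aq. HCl wash
Reagents that add atoms: trimethyltin hydroxide, C[Sn](C)(C)O
Why: Ester cleavage with Me3SnOH, a near-neutral reagent that delivers hydroxide to the tin-coordinated carbonyl and gives stannyl ester 10, which the dilute acid wash converts into 11. It is preferred to aqueous LiOH because C3–H is α to the carbonyl and β to O1, so a strongly basic hydrolysis could open the ring; benzyl ethers and the stilbene are unaffected.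

**Step 7**
Reactants: 11 carboxylic acid; 12 acetylacetone (pentane-2,4-dione)
Product: 15 1-[(2S,3S)-6-(benzyloxy)-2-[3,4-bis(benzyloxy)phenyl]-4-[(E)-4-(benzyloxy)styryl]-2,3-dihydrobenzofuran-3-yl]hexane-1,3,5-trione, via acyl imidazolide 13 (not isolated), via dilithium acetylacetone dianion 14 (not isolated)
Conditions: 11, 1,1'-carbonyldiimidazole (1.1 equiv), THF, rt; separately 12 (4 equiv), LiN(i-Pr)2 (8 equiv), THF, −78 → 0 °C; combine at −78 °C, → −20 °C; AcOH
Reagents that add atoms: none
Why: Claisen-type C-acylation of a 1,3-diketone dianion at its terminal carbon by an activated acyl derivative: 1,1'-carbonyldiimidazole turns 11 into imidazolide 13, and the terminal carbanion of 14 adds to it at −78 °C, with excess 14 absorbing the protons of the released imidazole and of the more acidic product. The imidazolide is used because a methyl ester would lose its acidic C3–H before being attacked; if 13 is deprotonated in part, the resulting ketene is captured by 14 to give the same product. C3 is epimerisable in 15 and should settle trans; the crude triketone is used promptly because acid would close it to a 4-pyranone.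

**Step 8**
Reactants: 15 triketone (trans-3-(3,5-dioxohexanoyl) compound)
Product: 17 5-[(2S,3S)-6-(benzyloxy)-2-[3,4-bis(benzyloxy)phenyl]-4-[(E)-4-(benzyloxy)styryl]-2,3-dihydrobenzofuran-3-yl]benzene-1,3-diol, via cyclic aldol 16 (not isolated)
Conditions: KOH (1 M aq., 10 equiv), MeOH/THF (degassed), Ar, 25 → 45 °C; then AcOH to pH 6 at 0 °C
Reagents that add atoms: none
Why: In aqueous-methanolic KOH 15 is held as the enolates of its two 1,3-dicarbonyl units, and the small equilibrium share in which C5' is enolised toward the terminal methyl while C1' is a free ketone closes the ring, C6' adding to C1' to give aldol 16. Loss of hydroxide by E1cB and enolisation of the two remaining carbonyls then give the benzene ring of 17, so one C–C bond (C1'–C6', ipso to ortho) and one ring are formed with water as the only by-product; the closest known reaction type is the base-mediated aldol cyclisation of 1,3,5-triketones to 5-substituted resorcinols, the fold that turns heptane-2,4,6-trione into orcinol. The closure is 6-(enolendo)-exo-trig, a favoured mode: both carbons of the reacting enolate C5'=C6' end up in the ring (so it is enolendo, not enolexo) and the carbonyl oxygen stays outside. No stereocentre is created, since the carbinol carbon of 16 has two identical ring arms and becomes sp2, and C2 and C3 are only carried through. The selectivity needed is aldol from the methyl terminus and not from C3, and aldol in preference to β-elimination of O1. The first is secured because addition from C3 onto C5' would give a quaternary centre that cannot dehydrate to an arene and so reverts, while the methyl-terminus adduct is drained by aromatisation; the second because the base is taken up by the far more acidic chain methylenes, so the C3 enolate is a minor species, and expulsion of O1 from it is the reverse of a 5-endo-trig closure with poor orbital overlap. Any C3 epimer should equilibrate through that enolate to the trans isomer before C1' becomes an aromatic carbon. Benzyl ethers and the stilbene are inert to hydroxide, and air is excluded and the work-up kept at pH 6 to avoid phenolate oxidation and acid-induced reactions of the benzylic ether.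

**Step 9**
Reactants: 17 tetra-O-benzyl resorcinol
Product: 18 scirpusin A, 4-[(2S,3S)-3-(3,5-dihydroxyphenyl)-6-hydroxy-4-[(E)-2-(4-hydroxyphenyl)ethenyl]-2,3-dihydrobenzofuran-2-yl]benzene-1,2-diol
Conditions: BCl3 (12 equiv), C6HMe5 (15 equiv), CH2Cl2, −78 °C; MeOH/CHCl3 quench at −78 °C
Reagents that add atoms: none
Why: Lewis-acid debenzylation with a non-basic cation scavenger: BCl3 activates each ether oxygen and the benzyl cation is transferred to pentamethylbenzene, which prevents Friedel–Crafts benzylation of the electron-rich rings. At −78 °C with a cold methanol quench the C2–O1 bond and the stilbene, which BBr3 at room temperature would endanger, should stay intact, and no stereocentre is touched.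

## Compound list

1 | 5,7-dihydroxy-4H-chromen-4-one (5,7-dihydroxychromone) | O=c1ccoc2cc(O)cc(O)c12 | starting material
2 | 7-(benzyloxy)-5-hydroxy-4H-chromen-4-one | O=c1ccoc2cc(OCc3ccccc3)cc(O)c12 | intermediate
3 | 7-(benzyloxy)-4-oxo-4H-chromen-5-yl trifluoromethanesulfonate | O=c1ccoc2cc(OCc3ccccc3)cc(OS(=O)(=O)C(F)(F)F)c12 | intermediate
4 | 3,4-bis(benzyloxy)phenylboronic acid | OB(O)c1ccc(OCc2ccccc2)c(OCc2ccccc2)c1 | starting material
5 | (2S)-7-(benzyloxy)-2-[3,4-bis(benzyloxy)phenyl]-4-oxochroman-5-yl trifluoromethanesulfonate | O=C1C[C@@H](c2ccc(OCc3ccccc3)c(OCc3ccccc3)c2)Oc2cc(OCc3ccccc3)cc(OS(=O)(=O)C(F)(F)F)c21 | intermediate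
6 | (2S)-7-(benzyloxy)-2-[3,4-bis(benzyloxy)phenyl]-4-methoxy-2H-chromen-5-yl trifluoromethanesulfonate (not isolated) | COC1=C[C@@H](c2ccc(OCc3ccccc3)c(OCc3ccccc3)c2)Oc2cc(OCc3ccccc3)cc(OS(=O)(=O)C(F)(F)F)c21 | intermediate
7 | methyl (2S,3S)-6-(benzyloxy)-2-[3,4-bis(benzyloxy)phenyl]-4-(trifluoromethylsulfonyloxy)-2,3-dihydrobenzofuran-3-carboxylate (2,3-trans) | O=S(=O)(Oc1cc(OCc3ccccc3)cc2c1[C@H](C(=O)OC)[C@@H](c1ccc(OCc3ccccc3)c(OCc3ccccc3)c1)O2)C(F)(F)F | intermediate
8 | 4-(benzyloxy)styrene | C=Cc1ccc(OCc2ccccc2)cc1 | starting material
9 | methyl (2S,3S)-6-(benzyloxy)-2-[3,4-bis(benzyloxy)phenyl]-4-[(E)-4-(benzyloxy)styryl]-2,3-dihydrobenzofuran-3-carboxylate | c1ccccc1COc1ccc(/C=C/c2cc(OCc4ccccc4)cc3c2[C@H](C(=O)OC)[C@@H](c2ccc(OCc4ccccc4)c(OCc4ccccc4)c2)O3)cc1 | intermediate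
10 | trimethylstannyl (2S,3S)-6-(benzyloxy)-2-[3,4-bis(benzyloxy)phenyl]-4-[(E)-4-(benzyloxy)styryl]-2,3-dihydrobenzofuran-3-carboxylate (not isolated) | c1ccccc1COc1ccc(/C=C/c2cc(OCc4ccccc4)cc3c2[C@H](C(=O)O[Sn](C)(C)C)[C@@H](c2ccc(OCc4ccccc4)c(OCc4ccccc4)c2)O3)cc1 | intermediate
11 | (2S,3S)-6-(benzyloxy)-2-[3,4-bis(benzyloxy)phenyl]-4-[(E)-4-(benzyloxy)styryl]-2,3-dihydrobenzofuran-3-carboxylic acid | c1ccccc1COc1ccc(/C=C/c2cc(OCc4ccccc4)cc3c2[C@H](C(=O)O)[C@@H](c2ccc(OCc4ccccc4)c(OCc4ccccc4)c2)O3)cc1 | intermediate
12 | acetylacetone (pentane-2,4-dione) | CC(=O)CC(C)=O | starting material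
13 | [(2S,3S)-6-(benzyloxy)-2-[3,4-bis(benzyloxy)phenyl]-4-[(E)-4-(benzyloxy)styryl]-2,3-dihydrobenzofuran-3-yl](1H-imidazol-1-yl)methanone (not isolated) | c1ccccc1COc1ccc(/C=C/c2cc(OCc4ccccc4)cc3c2[C@H](C(=O)n5ccnc5)[C@@H](c2ccc(OCc4ccccc4)c(OCc4ccccc4)c2)O3)cc1 | intermediate
14 | dilithium dianion of pentane-2,4-dione (not isolated) | [Li+].[Li+].C=C([O-])C=C(C)[O-] | intermediate
15 | 1-[(2S,3S)-6-(benzyloxy)-2-[3,4-bis(benzyloxy)phenyl]-4-[(E)-4-(benzyloxy)styryl]-2,3-dihydrobenzofuran-3-yl]hexane-1,3,5-trione (drawn as the triketo tautomer; key-step precursor) | c1ccccc1COc1ccc(/C=C/c2cc(OCc4ccccc4)cc3c2[C@H](C(=O)CC(=O)CC(C)=O)[C@@H](c2ccc(OCc4ccccc4)c(OCc4ccccc4)c2)O3)cc1 | intermediate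
16 | 5-[(2S,3S)-6-(benzyloxy)-2-[3,4-bis(benzyloxy)phenyl]-4-[(E)-4-(benzyloxy)styryl]-2,3-dihydrobenzofuran-3-yl]-5-hydroxycyclohexane-1,3-dione (not isolated) | c1ccccc1COc1ccc(/C=C/c2cc(OCc4ccccc4)cc3c2[C@H](C5(O)CC(=O)CC(=O)C5)[C@@H](c2ccc(OCc4ccccc4)c(OCc4ccccc4)c2)O3)cc1 | intermediate
17 | 5-[(2S,3S)-6-(benzyloxy)-2-[3,4-bis(benzyloxy)phenyl]-4-[(E)-4-(benzyloxy)styryl]-2,3-dihydrobenzofuran-3-yl]benzene-1,3-diol (key-step product) | c1ccccc1COc1ccc(/C=C/c2cc(OCc4ccccc4)cc3c2[C@H](c2cc(O)cc(O)c2)[C@@H](c2ccc(OCc4ccccc4)c(OCc4ccccc4)c2)O3)cc1 | intermediate
18 | scirpusin A | Oc1ccc(/C=C/c2cc(O)cc3c2[C@H](c2cc(O)cc(O)c2)[C@@H](c2ccc(O)c(O)c2)O3)cc1 | target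

## Step count and least certain steps

Total: 9 steps. Longest linear sequence: 9 steps (1 → 18); 4, 8 and 12 enter as purchased building blocks.

**Step 8 (key step).** What may go wrong: β-elimination of O1 from the C3 enolate (retro-oxa-Michael opening, which would destroy both stereocentres); an aldol so slow at the hindered C1' ketone that hydroxide cleaves the chain by retro-Claisen fragmentation; or aromatisation outrunning the equilibration of a C3 epimer. Fallback, from 15: the chain is lengthened by one carbon at its nucleophilic end so that the fold proceeds near neutrality. Deprotonation to the trianion with LiN(i-Pr)2 (3.3 equiv, THF, 0 °C) and carboxylation with CO2 should give 7-[(2S,3S)-6-(benzyloxy)-2-[3,4-bis(benzyloxy)phenyl]-4-[(E)-4-(benzyloxy)styryl]-2,3-dihydrobenzofuran-3-yl]-3,5,7-trioxoheptanoic acid F1. Its C2 methylene is acidic enough to close onto C7 in a pH 8–9 buffer at room temperature, giving 2,4-dihydroxy-6-[(2S,3S)-6-(benzyloxy)-2-[3,4-bis(benzyloxy)phenyl]-4-[(E)-4-(benzyloxy)styryl]-2,3-dihydrobenzofuran-3-yl]benzoic acid F2. Warming F2 in wet DMSO (about 100 °C) expels CO2 and rejoins the route at 17.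

**Step 4.** What may go wrong: migration of ring B from C2 to C3 or loss of hydrogen in place of the ring-A shift; slow enol-ether formation beside the peri triflate; attack of the iodane on the benzyloxy-substituted rings; acid-induced opening of the pyranone ring with erosion of the C2 configuration. Fallback, from 5: halogenation and shift are separated. α-Bromination with PhNMe3Br3 (THF, 0 °C) should give (2R,3R)-7-(benzyloxy)-2-[3,4-bis(benzyloxy)phenyl]-3-bromo-4-oxochroman-5-yl trifluoromethanesulfonate F3 (2,3-trans; same spatial arrangement at C2 as in 5). Ketalisation (HC(OMe)3, MeOH, TsOH) gives (2R,3R)-7-(benzyloxy)-2-[3,4-bis(benzyloxy)phenyl]-3-bromo-4,4-dimethoxychroman-5-yl trifluoromethanesulfonate F4. AgBF4 then triggers the same 1,2-shift of ring A by silver-assisted loss of bromide (the α-halo ketal rearrangement used for 2-arylalkanoic esters), and aqueous work-up rejoins the route at 7.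

**Step 7.** What may go wrong: proton abstraction at C3 of 13 by the dianion outrunning C–C bond formation, followed by capture of the ketene at the central carbon of the diketone or at oxygen; incomplete return of C3 to the trans configuration. Fallback, from 11 and 12: a base-free acylation. 11 is converted with (COCl)2 and catalytic DMF into (2S,3S)-6-(benzyloxy)-2-[3,4-bis(benzyloxy)phenyl]-4-[(E)-4-(benzyloxy)styryl]-2,3-dihydrobenzofuran-3-carbonyl chloride F5. 12 is converted with Me3SiOTf/Et3N into (3Z)-2,4-bis(trimethylsilyloxy)penta-1,3-diene F6. The two are combined in CH2Cl2 (−78 → 20 °C); the terminal carbon of F6 is acylated, and aqueous work-up gives 15, where the route is rejoined.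

**Step 3.** What may go wrong: insufficient facial selectivity with this 5,7-dioxygenated chromone; protodeboronation or homocoupling of the electron-rich boronic acid; catalyst loss if adventitious zerovalent palladium inserts into the aryl triflate. Fallback, from 2: the order is changed so that no C–O electrophile is present. The same conjugate addition of 4 to the free 5-hydroxychromone should give (2S)-7-(benzyloxy)-2-[3,4-bis(benzyloxy)phenyl]-5-hydroxychroman-4-one F7, a phenol whose enantiomeric purity can be raised by recrystallisation. Triflation at −78 °C (Tf2O, 2,6-lutidine, CH2Cl2), cold enough to avoid base-induced opening of the flavanone, rejoins the route at 5.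

**Step 9.** What may go wrong: ionisation of the C2–O1 bond by the Lewis acid (ring opening, epimerisation at C2); protonation of the stilbene by HCl on warming followed by attack of the resorcinol ring; incomplete cleavage of the last ether. Fallback, from 17: cleavage under basic, cation-free conditions. NaSEt in DMF at about 110 °C under argon removes benzyl groups by SN2 attack of thiolate on the benzylic carbon while the substrate is present as its phenolates; acidification to pH 6 rejoins the route at 18. No new compound is made (entry F0).

## Further compounds

F1 | step 8 | 7-[(2S,3S)-6-(benzyloxy)-2-[3,4-bis(benzyloxy)phenyl]-4-[(E)-4-(benzyloxy)styryl]-2,3-dihydrobenzofuran-3-yl]-3,5,7-trioxoheptanoic acid | c1ccccc1COc1ccc(/C=C/c2cc(OCc4ccccc4)cc3c2[C@H](C(=O)CC(=O)CC(=O)CC(=O)O)[C@@H](c2ccc(OCc4ccccc4)c(OCc4ccccc4)c2)O3)cc1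
F2 | step 8 | 2,4-dihydroxy-6-[(2S,3S)-6-(benzyloxy)-2-[3,4-bis(benzyloxy)phenyl]-4-[(E)-4-(benzyloxy)styryl]-2,3-dihydrobenzofuran-3-yl]benzoic acid | c1ccccc1COc1ccc(/C=C/c2cc(OCc4ccccc4)cc3c2[C@H](c2cc(O)cc(O)c2C(=O)O)[C@@H](c2ccc(OCc4ccccc4)c(OCc4ccccc4)c2)O3)cc1
F3 | step 4 | (2R,3R)-7-(benzyloxy)-2-[3,4-bis(benzyloxy)phenyl]-3-bromo-4-oxochroman-5-yl trifluoromethanesulfonate | O=C1[C@H](Br)[C@@H](c2ccc(OCc3ccccc3)c(OCc3ccccc3)c2)Oc2cc(OCc3ccccc3)cc(OS(=O)(=O)C(F)(F)F)c21
F4 | step 4 | (2R,3R)-7-(benzyloxy)-2-[3,4-bis(benzyloxy)phenyl]-3-bromo-4,4-dimethoxychroman-5-yl trifluoromethanesulfonate | COC1(OC)[C@H](Br)[C@@H](c2ccc(OCc3ccccc3)c(OCc3ccccc3)c2)Oc2cc(OCc3ccccc3)cc(OS(=O)(=O)C(F)(F)F)c21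
F5 | step 7 | (2S,3S)-6-(benzyloxy)-2-[3,4-bis(benzyloxy)phenyl]-4-[(E)-4-(benzyloxy)styryl]-2,3-dihydrobenzofuran-3-carbonyl chloride | c1ccccc1COc1ccc(/C=C/c2cc(OCc4ccccc4)cc3c2[C@H](C(=O)Cl)[C@@H](c2ccc(OCc4ccccc4)c(OCc4ccccc4)c2)O3)cc1
F6 | step 7 | (3Z)-2,4-bis(trimethylsilyloxy)penta-1,3-diene | C=C(O[Si](C)(C)C)/C=C(\O[Si](C)(C)C)C
F7 | step 3 | (2S)-7-(benzyloxy)-2-[3,4-bis(benzyloxy)phenyl]-5-hydroxychroman-4-one | O=C1C[C@@H](c2ccc(OCc3ccccc3)c(OCc3ccccc3)c2)Oc2cc(OCc3ccccc3)cc(O)c21
F0 | step 9 | none | none
A1 | alternative 1 | methyl (2S,3S)-trans-2-(3,4-dimethoxyphenyl)-6-methoxy-4-(trifluoromethylsulfonyloxy)-2,3-dihydrobenzofuran-3-carboxylate | O=S(=O)(Oc1cc(OC)cc2c1[C@H](C(=O)OC)[C@@H](c1ccc(OC)c(OC)c1)O2)C(F)(F)F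
A2 | alternative 1 | (2S)-2-(3,4-dimethoxyphenyl)-7-methoxy-4-oxochroman-5-yl trifluoromethanesulfonate | O=C1C[C@@H](c2ccc(OC)c(OC)c2)Oc2cc(OC)cc(OS(=O)(=O)C(F)(F)F)c21
A3 | alternative 2 | (2R,3S)-cis-4-bromo-2-(3,4-dimethoxyphenyl)-3-(3,5-dimethoxyphenyl)-6-methoxy-2,3-dihydrobenzofuran | Brc1cc(OC)cc2c1[C@H](c1cc(OC)cc(OC)c1)[C@H](c1ccc(OC)c(OC)c1)O2
A4 | alternative 2 | [2-bromo-6-(3,4-dimethoxybenzyloxy)-4-methoxyphenyl](3,5-dimethoxyphenyl)methanone hydrazone | NN=C(c1cc(OC)cc(OC)c1)c1c(Br)cc(OC)cc1OCc1ccc(OC)c(OC)c1
A5 | alternative 2 | (2S,3S)-trans-4-bromo-2-(3,4-dimethoxyphenyl)-3-(3,5-dimethoxyphenyl)-6-methoxy-2,3-dihydrobenzofuran | Brc1cc(OC)cc2c1[C@H](c1cc(OC)cc(OC)c1)[C@@H](c1ccc(OC)c(OC)c1)O2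
A6 | alternative 3 | (2S,3S)-trans-4-bromo-2-[3,4-bis(methylsulfonyloxy)phenyl]-3-(3,5-dimethoxyphenyl)-6-methoxy-2,3-dihydrobenzofuran | Brc1cc(OC)cc2c1[C@H](c1cc(OC)cc(OC)c1)[C@@H](c1ccc(OS(C)(=O)=O)c(OS(C)(=O)=O)c1)O2
A7 | alternative 3 | (2R,3R)-2-[3,4-bis(methylsulfonyloxy)phenyl]-3-(3,5-dimethoxyphenyl)oxirane | COc1cc(OC)cc([C@H]2O[C@@H]2c2ccc(OS(C)(=O)=O)c(OS(C)(=O)=O)c2)c1
A8 | alternative 3 | 2-bromo-4-methoxy-6-(trimethylsilyl)phenyl trifluoromethanesulfonate | C[Si](C)(C)c1cc(OC)cc(Br)c1OS(=O)(=O)C(F)(F)F
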